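All runs are simulated with made-up constants, and the scatter is random.

Look at the lag first.

| flask | free monomer | initiator | temperature | remark | time |
|---|---|---|---|---|---|
| teal | 52 mM | 0.33 mol% | 39 °C | run made earlier |  |
| green | 81 mM | 0.33 mol% | 47 °C | run made earlier |  |
| blue | 37 mM | 0.17 mol% | 39 °C | run made earlier |  |
| elm | 37 mM | 0.33 mol% | 50 °C |  | 4.0 h |
| birch | 37 mM | 0.33 mol% | 35 °C |  | 4.0 h |

| run | time / h | monomer in chains / % | free monomer / % |
|---|---|---|---|
| teal | 0.417 | 1 | 99 |
| teal | 0.667 | 0 | 101 |
| teal | 0.833 | 1 | 100 |
| teal | 1.33 | 3 | 102 |
| teal | 2.00 | 7 | 94 |
| teal | 3.00 | 14 | 87 |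
| teal | 5.00 | 30 | 69 |
| green | 0.250 | 0 | 101 |
| green | 0.333 | 2 | 98 |
| green | 0.500 | 3 | 97 |
| green | 0.667 | 4 | 94 |
| green | 1.00 | 9 | 88 |
| green | 1.50 | 22 | 79 |
| green | 3.00 | 54 | 49 |
| blue | 0.417 | 2 | 99 |
| blue | 0.667 | 0 | 100 |
| blue | 1.33 | 1 | 100 |
| blue | 2.50 | 2 | 96 |
| blue | 5.00 | 12 | 92 |

(readings scatter by 1.5 percentage points)



* the flask that ends with the higher amount of monomer in chains, in percent of the free monomer charged, or "neither" when 2 percentage points or less lies between them (elm / birch / neither)
* final monomer in chains, as a percentage of the free monomer charged, in elm
* final monomer in chains, as a percentage of the free monomer charged, in birch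

What do the runs show? In the teal run the chains hold 1 % at 0.833 h but 30 % at 5.00 h, and chains plus free monomer stay near the whole charge, so reacted monomer can be read as monomer in chains.

What does that lag mean? Write f for the free fraction. With a constant catalyst, −ln f climbs in a straight line, but in these readings it climbs roughly as t squared, so I take it that something active piles up in the flask. If free monomer and initiator make it, its supply goes as c(free monomer)·c(initiator), which is loading times c(free monomer) squared.

Taking f as the mean of the free monomer reading and of what the chains reading leaves, teal at 3.00 h reads −ln f = 0.145. Call this the start-up number X: −ln f as expected from loading, c(free monomer) squared and t squared, at a given temperature.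

Why the square? Scaled to blue, X is 0.105, and blue reads 0.105. Blue changes loading and c(free monomer) together, so this test takes the loading at first power; the first power of c(free monomer) then expects 13.7 % reacted where the blue readings show 10.0 %, with readings good to 1.5 percentage points.

And temperature? Green at 1.50 h reads 0.242, which is 2.75 times the scaled teal value. I carry that factor as a straight line in ln X over these few degrees.

So elm? X is 0.525.

Isn't that too large for a law that holds the free monomer at its charge? It is, so I go round again. Feeding f back into the supply and integrating twice gives X(1 − X/6), which is 0.479, or 38.1 % in chains for elm. I still hold the initiator at its charge.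

Birch has X = 0.0787, and the same correction gives 7.47 %, so my answer is elm.

The forecast, holding that “c is proportional to initiator concentration”, also names elm, with 8 % for birch and, higher than my figure, 65 % for elm.

The flasks give elm: 36.1 % in elm and 8.02 % in birch.

    free monomer + living end → monomer in chains + living end, rate k1*[living end]*[free monomer] (k = 2030 /M/h, Ea = 40.0 kJ/mol)
    initiator ⇌ dormant form (K = 0.370, k = 1.27 /h, Ea = 97.0 kJ/mol, ΔH = −43.0 kJ/mol)
    free monomer + initiator → living end + monomer in chains (k = 1.61 /M/h, Ea = 55.0 kJ/mol)
    (constants at 35 °C)

In elm, chain growth, pseudo-first-order in free monomer at a given c(living end), uses free monomer 440 times as fast as the start step at 2.54 h, when the half-life of free monomer by chain growth is 4.8 h. By 4.00 h that ratio stands at 680, with 0.0462 mM of living end present and −ln f = 0.447 against my 0.479. For a neighbour of elm with 22 mM of free monomer, its loading, temperature and time as in elm, X is 0.186, which reckons 16.5 % in chains, and that flask ends with 16.1 %.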